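**Plan**

- Ring A of the target is a benzoate (C1 carboxyl) with oxygen on C3 and C5, chlorine on C4 between them and the diaryl ether oxygen on C2, between the phenol carbon and C1. One oxidation level lower this is a 4-aryloxy-2-chlorocyclohexane-1,3-dione 5-carboxylate, so ring A can be closed from an open chain and aromatised afterwards.
- Retrosynthetic cuts: ring A C1–C2 (Michael) and C4–C5 (Claisen); then the ether O–C2 bond (phenol plus chloroacetone) and the ring B aryl–CO2H bond (carbonylation of a bromide that stands in for the acid).
- Forward: ring B comes from 3,5-dimethoxytoluene and receives bromine and the acetonyl ether (steps 1–3). Ring A closes in step 4. Chlorination, O-methylation and dehydrogenation fix its substituents (steps 5–7). The ring B carboxyl is then added and both rings are unmasked (steps 8–10).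
- Stereochemistry: the target has none. The two centres made in step 4 (racemic, trans) are erased in step 7.

Key step: step 4

Remark: compounds 8–11 are racemic and are drawn as one enantiomer of the relative configuration named. Compound 10 is drawn as one of its two enol tautomers. Salts and boron-bound forms that the work-up returns to the named compound carry no number of their own.

**Route**

Step 1
Reactants: 1 3,5-dimethoxytoluene
Product: 3 2-bromo-1,3-dimethoxy-5-methylbenzene, via aryllithium 2 (not isolated)
Conditions: n-BuLi, THF, 0 °C → rt; then BrCH2CH2Br, −78 °C → rt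
Reagents that add atoms: n-butyllithium, [Li]CCCC (the lithium of 2); 1,2-dibromoethane, BrCCBr (the bromine of 3)
Why: Directed ortho-metalation removes the hydrogen between the two methoxy groups, and the aryllithium takes bromine from 1,2-dibromoethane with loss of ethene, which places the halogen where electrophilic bromination would not.

Step 2
Reactants: 3 2-bromo-1,3-dimethoxy-5-methylbenzene
Product: 4 2-bromo-3-methoxy-5-methylphenol
Conditions: NaSEt, DMF, 110 °C; then aq. HCl
Reagents that add atoms: none
Why: SN2 demethylation of an aryl methyl ether by thiolate, known for this dimethoxyarene without the bromine, should stop after one methyl group because the phenoxide formed is a far poorer leaving group for a second displacement, and the unactivated aryl bromide is not substituted.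

Step 3
Reactants: 4 2-bromo-3-methoxy-5-methylphenol; 5 chloroacetone
Product: 6 1-(2-bromo-3-methoxy-5-methylphenoxy)propan-2-one
Conditions: K2CO3, KI (cat.), acetone, reflux
Reagents that add atoms: none
Why: Williamson ether synthesis of a phenoxide with an α-chloro ketone (iodide exchange speeds the displacement) is the standard way to aryloxyacetones, and the weak base avoids aldol self-condensation.

Step 4
Reactants: 6 1-(2-bromo-3-methoxy-5-methylphenoxy)propan-2-one; 7 dimethyl fumarate
Product: 9 racemic trans methyl (1R*,2S*)-2-(2-bromo-3-methoxy-5-methylphenoxy)-3,5-dioxocyclohexane-1-carboxylate, via Michael adduct 8 (not isolated)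
Conditions: KOt-Bu (2.2 equiv), THF, −20 °C; 7 added slowly, → rt; then cold aq. HCl to pH 3
Reagents that add atoms: none
Why: KOt-Bu equilibrates the enolates of 6, and the one at the aryloxy-bearing carbon, the more acidic site, adds to dimethyl fumarate (Michael addition), which joins the future ether carbon to the future carboxyl-bearing carbon and gives 8. After proton transfer the methyl ketone enolate attacks the distal ester of 8 in a 6-exo-trig Claisen closure with loss of methoxide, joining the future chlorine-bearing carbon to the future methoxy-bearing carbon, and the ring rests as its potassium 1,3-diketonate until the acid quench. The closest known reaction type is the consecutive Michael–Claisen synthesis of cyclohexane-1,3-diones from substituted acetones and α,β-unsaturated esters with KOt-Bu, where the substituted carbon also makes the Michael bond and the methyl group the Claisen bond, together with the base closure of acetonylsuccinates to 3,5-dioxocyclohexanecarboxylates, which shows that the six-membered dione wins over 5-exo-trig attack on the nearer ester. The two new stereocentres are under thermodynamic control: the aryloxy carbon epimerises through its enolate (in 8 and, after the quench, in 9), so the trans isomer with both substituents equatorial should prevail, as a racemate, and both centres are erased in step 7. The step needs Michael addition through the aryloxy carbon rather than the methyl group and no E1cB loss of the ring B phenoxide from the β-aryloxy ester; the first is secured by the acidifying oxygen substituent and the reversibility of the Michael addition, the second by low temperature, fast ring closure and the diketonate form of 9, in which a second deprotonation next to the ester is out of reach. The bromine of ring B, which has oxygen on both neighbouring carbons and so no ortho hydrogen for aryne formation, is inert to the base and stands in for a carboxyl group that the carbanion would attack.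

Step 5
Reactants: 9 methyl (1R*,2S*)-2-(2-bromo-3-methoxy-5-methylphenoxy)-3,5-dioxocyclohexane-1-carboxylate
Product: 10 methyl (1R*,2S*)-2-(2-bromo-3-methoxy-5-methylphenoxy)-4-chloro-5-hydroxy-3-oxocyclohex-4-ene-1-carboxylate (enol form of the 4-chloro-3,5-dione)
Conditions: NCS (1.0 equiv), CH2Cl2, 0 °C
Reagents that add atoms: N-chlorosuccinimide, O=C1CCC(=O)N1Cl
Why: Electrophilic chlorination of the enol of a cyclic 1,3-dione by N-chlorosuccinimide goes only at the carbon between the two carbonyl groups and far faster than chlorination of the aryl ether ring B, so the chlorine is placed without a regiochemical choice.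

Step 6
Reactants: 10 methyl (1R*,2S*)-2-(2-bromo-3-methoxy-5-methylphenoxy)-4-chloro-5-hydroxy-3-oxocyclohex-4-ene-1-carboxylate
Product: 11 methyl (1R*,2S*)-2-(2-bromo-3-methoxy-5-methylphenoxy)-4-chloro-5-methoxy-3-oxocyclohex-4-ene-1-carboxylate
Conditions: HC(OMe)3, MeOH, TsOH·H2O (cat.), rt → 40 °C
Reagents that add atoms: methanol, CO; trimethyl orthoformate, COC(OC)OC (takes up the water and releases methanol)
Why: Acid-catalysed formation of a vinylogous ester from a 1,3-dione is reversible and should settle on the isomer with the methoxy group on the carbonyl carbon next to the CH2 group, because a methoxy group squeezed between the chlorine and the aryloxy-bearing carbon is disfavoured (the usual outcome for 4-substituted cyclohexane-1,3-diones), and no base is present that could eliminate the β-aryloxy ester.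

Step 7
Reactants: 11 methyl (1R*,2S*)-2-(2-bromo-3-methoxy-5-methylphenoxy)-4-chloro-5-methoxy-3-oxocyclohex-4-ene-1-carboxylate
Product: 12 methyl 2-(2-bromo-3-methoxy-5-methylphenoxy)-4-chloro-3-hydroxy-5-methoxybenzoate
Conditions: DDQ, TsOH (cat.), 1,4-dioxane, 80 °C
Reagents that add atoms: none
Why: Dehydrogenation of a 3-alkoxycyclohexenone to a resorcinol monoether with DDQ should proceed by acid-catalysed enolisation towards the aryloxy carbon to a cyclohexa-1,3-diene, hydride abstraction to a cation stabilised by both ring oxygens and proton loss, which leaves the ketone oxygen as the phenol, removes both stereocentres and does not touch the methyl group or the bromide of ring B.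

Step 8
Reactants: 12 methyl 2-(2-bromo-3-methoxy-5-methylphenoxy)-4-chloro-3-hydroxy-5-methoxybenzoate
Product: 13 methyl 2-[3-chloro-2-hydroxy-4-methoxy-6-(methoxycarbonyl)phenoxy]-6-methoxy-4-methylbenzoate
Conditions: Pd(OAc)2 (5 mol %), Xantphos, CO (5 bar), Et3N, MeOH–toluene, 100 °C
Reagents that add atoms: carbon monoxide, [C-]#[O+]; methanol, CO
Why: In this palladium-catalysed methoxycarbonylation of an aryl bromide, zerovalent palladium inserts into the C–Br bond and not into the stronger C–Cl bond of the electron-rich ring A, CO insertion gives the acylpalladium and methanol releases the ester; if the neighbouring ring A phenol captures the acyl group instead, the seven-membered lactone so formed (compound F4 of the fallback to step 6) is opened to the same diacid in step 9.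

Step 9
Reactants: 13 methyl 2-[3-chloro-2-hydroxy-4-methoxy-6-(methoxycarbonyl)phenoxy]-6-methoxy-4-methylbenzoate
Product: 14 2-(6-carboxy-3-chloro-2-hydroxy-4-methoxyphenoxy)-6-methoxy-4-methylbenzoic acid
Conditions: KOH, H2O–DMSO, 80 °C; then aq. HCl, 0 °C
Reagents that add atoms: potassium hydroxide, [K+].[OH-] (one oxygen of each new carboxyl group)
Why: Saponification (BAc2) of both methyl esters needs hydroxide in aqueous DMSO with heating because the ring B ester lies between two ortho oxygen substituents, while the diaryl ether, the aryl chloride and the methyl ethers are stable to base and cold acidification avoids decarboxylation.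

Step 10
Reactants: 14 2-(6-carboxy-3-chloro-2-hydroxy-4-methoxyphenoxy)-6-methoxy-4-methylbenzoic acid
Product: 15 2-(6-carboxy-3-chloro-2-hydroxy-4-methoxyphenoxy)-6-hydroxy-4-methylbenzoic acid (the target)
Conditions: BCl3 (excess), CH2Cl2, −78 → 0 °C; then H2O
Reagents that add atoms: none
Why: Chelation-controlled demethylation with BCl3 should be selective: boron bound to the ring B carboxyl group coordinates the ortho methoxy oxygen in a six-membered chelate and chloride removes that methyl group, whereas the ring A methoxy group has no carbonyl group ortho to it and should survive these mild conditions.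

**Compound list**

1 | 3,5-dimethoxytoluene | COc1cc(C)cc(OC)c1 | starting material
2 | (2,6-dimethoxy-4-methylphenyl)lithium | [Li]c1c(OC)cc(C)cc1OC | intermediate (not isolated)
3 | 2-bromo-1,3-dimethoxy-5-methylbenzene | COc1cc(C)cc(OC)c1Br | intermediate
4 | 2-bromo-3-methoxy-5-methylphenol | COc1cc(C)cc(O)c1Br | intermediate
5 | chloroacetone | CC(=O)CCl | starting material
6 | 1-(2-bromo-3-methoxy-5-methylphenoxy)propan-2-one | CC(=O)COc1cc(C)cc(OC)c1Br | intermediate
7 | dimethyl fumarate | COC(=O)/C=C/C(=O)OC | starting material
8 | dimethyl (2R*)-2-[(1S*)-1-(2-bromo-3-methoxy-5-methylphenoxy)-2-oxopropyl]butanedioate (racemic; the aryloxy carbon epimerises) | CC(=O)[C@@H](Oc1cc(C)cc(OC)c1Br)[C@H](C(=O)OC)CC(=O)OC | intermediate (not isolated)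
9 | methyl (1R*,2S*)-2-(2-bromo-3-methoxy-5-methylphenoxy)-3,5-dioxocyclohexane-1-carboxylate (racemic, trans) | O=C1CC(=O)[C@@H](Oc2cc(C)cc(OC)c2Br)[C@H](C(=O)OC)C1 | intermediate
10 | methyl (1R*,2S*)-2-(2-bromo-3-methoxy-5-methylphenoxy)-4-chloro-5-hydroxy-3-oxocyclohex-4-ene-1-carboxylate (racemic, trans; enol of the chlorodione) | OC1=C(Cl)C(=O)[C@@H](Oc2cc(C)cc(OC)c2Br)[C@H](C(=O)OC)C1 | intermediate
11 | methyl (1R*,2S*)-2-(2-bromo-3-methoxy-5-methylphenoxy)-4-chloro-5-methoxy-3-oxocyclohex-4-ene-1-carboxylate (racemic, trans) | COC1=C(Cl)C(=O)[C@@H](Oc2cc(C)cc(OC)c2Br)[C@H](C(=O)OC)C1 | intermediate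
12 | methyl 2-(2-bromo-3-methoxy-5-methylphenoxy)-4-chloro-3-hydroxy-5-methoxybenzoate | COC(=O)c1cc(OC)c(Cl)c(O)c1Oc1cc(C)cc(OC)c1Br | intermediate
13 | methyl 2-[3-chloro-2-hydroxy-4-methoxy-6-(methoxycarbonyl)phenoxy]-6-methoxy-4-methylbenzoate | COC(=O)c1cc(OC)c(Cl)c(O)c1Oc1cc(C)cc(OC)c1C(=O)OC | intermediate
14 | 2-(6-carboxy-3-chloro-2-hydroxy-4-methoxyphenoxy)-6-methoxy-4-methylbenzoic acid | OC(=O)c1cc(OC)c(Cl)c(O)c1Oc1cc(C)cc(OC)c1C(=O)O | intermediate
15 | 2-(6-carboxy-3-chloro-2-hydroxy-4-methoxyphenoxy)-6-hydroxy-4-methylbenzoic acid (achiral) | COc1cc(C(=O)O)c(Oc2cc(C)cc(O)c2C(=O)O)c(O)c1Cl | target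

**Step count**

Total steps: 10. Longest linear sequence: 10 steps (1 to 15).

**Steps most likely to fail**

Step 4. The conjugate addition may also run through the methyl-side enolate, the alkoxide may oligomerise the fumarate, or the open-chain adduct may shed the ring B phenoxide by E1cB before the ring closes. The fallback sets out from 6 and separates the two bond formations. Soft enolisation (TMSOTf, Et3N, CH2Cl2, 0 °C) should give the more substituted silyl enol ether (Z)-[1-(2-bromo-3-methoxy-5-methylphenoxy)prop-1-en-2-yl]oxy(trimethyl)silane F1. A Mukaiyama–Michael addition of F1 to 7 promoted by TiCl4 (CH2Cl2, −78 °C) makes the first bond under Lewis acidic conditions and comes back to the route at 8, which is now isolated. Compound 8 is then closed to 9 with NaOMe in MeOH (0 °C → rt), the Claisen closure known for acetonylsuccinates, and the route continues with step 5.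

Step 6. The methylation may not discriminate well between the two dione oxygens. The fallback sets out from 10 and lets the geometry of the molecule choose the oxygen. The free enol is dehydrogenated with DDQ (dioxane, 80 °C) to the resorcinol methyl 2-(2-bromo-3-methoxy-5-methylphenoxy)-4-chloro-3,5-dihydroxybenzoate F2. Carbonylation of the bromide without any alcohol (Pd(OAc)2, Xantphos, CO, Et3N, toluene, 100 °C) leaves the acylpalladium only the phenol next to the ether oxygen as a partner, which closes the seven-membered lactone methyl 9-chloro-8-hydroxy-1-methoxy-3-methyl-11-oxo-11H-dibenzo[b,e][1,4]dioxepine-6-carboxylate F3. The single remaining phenol is methylated (MeI, K2CO3, acetone) to methyl 9-chloro-1,8-dimethoxy-3-methyl-11-oxo-11H-dibenzo[b,e][1,4]dioxepine-6-carboxylate F4. The KOH treatment of step 9 opens the lactone and the ester, and the route is rejoined at 14.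

Step 7. Enolisation may be slow, so that at the temperature it needs the ring B phenol is eliminated across the ester-bearing carbon faster than hydride is abstracted. The fallback sets out from 11 and forms the diene before the oxidant is added. Silylation (TMSOTf, Et3N, CH2Cl2, −20 °C) should give the racemic silyl dienol ether methyl 2-(2-bromo-3-methoxy-5-methylphenoxy)-4-chloro-5-methoxy-3-[(trimethylsilyl)oxy]cyclohexa-2,4-diene-1-carboxylate F5. DDQ at 0 °C (or a Saegusa–Ito oxidation with Pd(OAc)2 in MeCN) then aromatises it to the aryl silyl ether methyl 2-(2-bromo-3-methoxy-5-methylphenoxy)-4-chloro-5-methoxy-3-[(trimethylsilyl)oxy]benzoate F6. Acidic work-up removes the silyl group and the route is rejoined at 12.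

**Further compounds**

F1 | step 4 | (Z)-[1-(2-bromo-3-methoxy-5-methylphenoxy)prop-1-en-2-yl]oxy(trimethyl)silane | C/C(O[Si](C)(C)C)=C/Oc1cc(C)cc(OC)c1Br
F2 | step 6 | methyl 2-(2-bromo-3-methoxy-5-methylphenoxy)-4-chloro-3,5-dihydroxybenzoate | COC(=O)c1cc(O)c(Cl)c(O)c1Oc1cc(C)cc(OC)c1Br
F3 | step 6 | methyl 9-chloro-8-hydroxy-1-methoxy-3-methyl-11-oxo-11H-dibenzo[b,e][1,4]dioxepine-6-carboxylate | COC(=O)c1cc(O)c(Cl)c2OC(=O)c3c(OC)cc(C)cc3Oc12
F4 | step 6 | methyl 9-chloro-1,8-dimethoxy-3-methyl-11-oxo-11H-dibenzo[b,e][1,4]dioxepine-6-carboxylate | COC(=O)c1cc(OC)c(Cl)c2OC(=O)c3c(OC)cc(C)cc3Oc12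
F5 | step 7 | methyl 2-(2-bromo-3-methoxy-5-methylphenoxy)-4-chloro-5-methoxy-3-[(trimethylsilyl)oxy]cyclohexa-2,4-diene-1-carboxylate (racemic) | COC(=O)C1CC(OC)=C(Cl)C(O[Si](C)(C)C)=C1Oc1cc(C)cc(OC)c1Br
F6 | step 7 | methyl 2-(2-bromo-3-methoxy-5-methylphenoxy)-4-chloro-5-methoxy-3-[(trimethylsilyl)oxy]benzoate | COC(=O)c1cc(OC)c(Cl)c(O[Si](C)(C)C)c1Oc1cc(C)cc(OC)c1Br
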